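**Plan**
1. Retrosynthesis: the quinone is traced to a 2,6-dialkylphenol and both ketones to carbinols. The long chain is cut at ArCH2–CH= (Pd coupling), across C(Me)=CH (methylalumination of an alkyne), at CH(OH)–CH2C≡CH (propargylation) and at the arm CH2–CHO bond (one-carbon homologation). The prenyl ketone is cut at its C=C (cross-metathesis) and at C(OH)–CH2 (allyl addition), which leaves aldehyde 11.
2. Enabling feature: cyclopentane C1 carries a methyl and an acyl carbon beside quaternary C2. A 1-methylcyclohexene oxide gives exactly this when the ring CH2 on its secondary epoxide carbon shifts to the methyl-bearing carbon, so 11 is cut at the C1–C5 ring bond back to epoxide 10.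
3. Epoxide 10 goes back through homoallylic alcohol 8 to ethyl 2-oxocyclohexanecarboxylate; the C2 methyl enters by enol-triflate coupling.
4. Forward: purchased six-membered ring → quaternary centre → syn-epoxide → ring contraction to the cyclopentane (the only ring made) → C1 chain (allyl, metathesis) → C2 arm (homologation, propargylation) → aryl coupling → quinone, then ketones.
5. Stereochemistry: C2 comes from an auxiliary-controlled methylation; C1 is relayed from it by hydroxyl-directed epoxidation and the stereospecific anti 1,2-shift; the E-alkene comes from syn-carboalumination; the carbinol centres are transient.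

Key step: step 8

**Remarks (assumptions)**
- Step 2: lithiated valine-ester enamines of β-keto esters are known to give either antipode of the α-methyl product depending on the lithium ligand (HMPA in toluene versus THF or dioxolane). The regime written is taken to give the (S)-ketone; the other ligand or the L-valine auxiliary would be used if the sense proved opposite.
- The carbinol centres made in steps 9 and 15 are carried as epimer mixtures (left undefined in the SMILES) because both are oxidised in step 22. Deprotonated forms (enolates, alkoxides) of numbered compounds get no separate numbers.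

**Route**

Step 1
Reactants: 1 ethyl 2-oxocyclohexane-1-carboxylate; 2 D-valine tert-butyl ester
Product: 3 ethyl 2-{[(2R)-1-tert-butoxy-3-methyl-1-oxobutan-2-yl]amino}cyclohex-1-ene-1-carboxylate
Conditions: TsOH (cat.), toluene, reflux, Dean–Stark
Reagents that add atoms: none
Why: Acid-catalysed condensation of a β-keto ester with a primary amine gives the conjugated, hydrogen-bonded enamino ester and places the valine auxiliary next to the carbon to be alkylated.

Step 2
Reactants: 3 enamino ester
Product: 5 ethyl (1S)-1-methyl-2-oxocyclohexane-1-carboxylate, via alkylated imine 4 (not isolated)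
Conditions: LDA, toluene, −78 °C; HMPA (1 equiv), MeI, −78 → −50 °C; then 1 M aq. HCl, rt
Reagents that add atoms: iodomethane CI; water O
Why: Auxiliary-controlled alkylation of a chelated lithio-enamine (aza-enolate): lithium bridges the nitrogen and the valine ester carbonyl, methyl iodide enters from the Re face of C1 under these conditions to set the quaternary (S)-centre, and hydrolysis of the imine releases the ketone and the auxiliary.

Step 3
Reactants: 5 ethyl (1S)-1-methyl-2-oxocyclohexane-1-carboxylate
Product: 6 ethyl (1S)-1-methyl-2-{[(trifluoromethyl)sulfonyl]oxy}cyclohex-2-ene-1-carboxylate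
Conditions: KHMDS, THF, −78 °C; PhNTf2, −78 → 0 °C
Reagents that add atoms: N-phenylbis(trifluoromethanesulfonimide) O=S(=O)(N(c1ccccc1)S(=O)(=O)C(F)(F)F)C(F)(F)F
Why: Enol triflate formation by O-sulfonylation of the potassium enolate, which can form only toward C3 because C1 is quaternary, so the position of the future alkene is unambiguous.

Step 4
Reactants: 6 enol triflate
Product: 7 ethyl (1S)-1,2-dimethylcyclohex-2-ene-1-carboxylate
Conditions: MeMgBr, Fe(acac)3 (5 mol %), THF/NMP, −30 → 0 °C
Reagents that add atoms: methylmagnesium bromide C[Mg]Br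
Why: Iron-catalysed Kumada-type coupling of an alkenyl triflate with a methyl Grignard reagent is fast at low temperature, spares the hindered ester and puts the methyl on the alkene carbon next to the quaternary centre.

Step 5
Reactants: 7 ethyl (1S)-1,2-dimethylcyclohex-2-ene-1-carboxylate
Product: 8 [(1S)-1,2-dimethylcyclohex-2-en-1-yl]methanol
Conditions: LiAlH4, Et2O, 0 °C → rt
Reagents that add atoms: none
Why: Hydride reduction of the ester gives the homoallylic primary alcohol that will direct the epoxidation; the stereocentre is not involved.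

Step 6
Reactants: 8 [(1S)-1,2-dimethylcyclohex-2-en-1-yl]methanol
Product: 9 [(1S,2R,6R)-1,2-dimethyl-7-oxabicyclo[4.1.0]heptan-2-yl]methanol (epoxide oxygen cis to CH2OH)
Conditions: VO(acac)2 (5 mol %), t-BuOOH, CH2Cl2, 0 °C → rt
Reagents that add atoms: tert-butyl hydroperoxide CC(C)(C)OO
Why: Hydroxyl-directed vanadium-catalysed epoxidation of a homoallylic alcohol: the peroxide is delivered within the vanadate ester of the CH2OH group to the alkene face the arm occupies, which sets both epoxide carbons with oxygen cis to the arm.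

Step 7
Reactants: 9 syn-epoxy alcohol
Product: 10 tert-butyl{[(1S,2R,6R)-1,2-dimethyl-7-oxabicyclo[4.1.0]heptan-2-yl]methoxy}dimethylsilane
Conditions: TBSCl, imidazole, DMF, rt
Reagents that add atoms: tert-butyldimethylsilyl chloride CC(C)(C)[Si](C)(C)Cl
Why: Silylation of the primary alcohol removes a Lewis-basic, nucleophilic hydroxyl before the Lewis-acid step.

Step 8
Reactants: 10 syn-epoxy silyl ether
Product: 11 (1R,2S)-2-{[(tert-butyldimethylsilyl)oxy]methyl}-1,2-dimethylcyclopentane-1-carbaldehyde
Conditions: MABR [methylaluminium bis(4-bromo-2,6-di-tert-butylphenoxide), 1.5 equiv], CH2Cl2, −78 → −40 °C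
Reagents that add atoms: none
Why: Meinwald (semipinacol) rearrangement: aluminium binds the epoxide oxygen, the C–O bond to the methyl-bearing tertiary carbon lengthens, and the ring CH2 on the secondary epoxide carbon shifts to it from the face opposite the departing oxygen while that secondary carbon becomes the formyl group. The closest known reaction type is the ring contraction of 1-methylcyclohexene oxides to 1-methylcyclopentanecarbaldehydes promoted by bulky aluminium aryloxides. The cyclopentane closes by a suprafacial 1,2-alkyl shift, a six-to-five ring contraction in which the new C1–C5 bond forms with inversion at the tertiary terminus. The new quaternary centre is therefore fixed by the epoxide configuration from step 6: oxygen leaves from the face of the CH2OTBS arm, C5 enters from the other face, and the formyl group ends cis to the arm with the two methyls cis. The step needs ring-carbon rather than hydride migration and no shift from the neighbouring quaternary carbon; the push of the aluminium-bound oxygen limits migration to groups on the carbon that carries it, and the bulky aryloxide promoter is the one documented to favour alkyl over hydride shift in trisubstituted epoxides.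

Step 9
Reactants: 11 cyclopentane carbaldehyde
Product: 12 1-[(1R,2S)-2-{[(tert-butyldimethylsilyl)oxy]methyl}-1,2-dimethylcyclopentyl]but-3-en-1-ol (carbinol epimers)
Conditions: allylMgBr, Et2O, −78 → 0 °C
Reagents that add atoms: allylmagnesium bromide C=CC[Mg]Br
Why: Grignard addition of the small, highly reactive allyl reagent to the neopentyl, non-enolisable aldehyde gives the homoallylic alcohol, whose new carbinol centre is removed by oxidation in step 22.

Step 10
Reactants: 12 homoallylic alcohol
Product: 13 1-[(1R,2S)-2-{[(tert-butyldimethylsilyl)oxy]methyl}-1,2-dimethylcyclopentyl]-4-methylpent-3-en-1-ol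
Conditions: Grubbs II (5 mol %), 2-methyl-2-butene (excess), CH2Cl2, 40 °C
Reagents that add atoms: 2-methyl-2-butene CC=C(C)C
Why: Olefin cross-metathesis of the terminal alkene with excess 2-methyl-2-butene (propene extruded) converts the allyl into the prenyl group without touching the hindered carbinol.

Step 11
Reactants: 13 prenyl carbinol
Product: 14 tert-butyl({1-[(1R,2S)-2-{[(tert-butyldimethylsilyl)oxy]methyl}-1,2-dimethylcyclopentyl]-4-methylpent-3-en-1-yl}oxy)dimethylsilane
Conditions: TBSOTf, 2,6-lutidine, CH2Cl2, 0 °C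
Reagents that add atoms: tert-butyldimethylsilyl triflate CC(C)(C)[Si](C)(C)OS(=O)(=O)C(F)(F)F
Why: Silyl triflate/lutidine silylation masks the hindered secondary alcohol so that it cannot form lactols with the aldehydes later generated on the neighbouring arm.

Step 12
Reactants: 14 bis-silyl ether
Product: 15 [(1S,2R)-2-{1-[(tert-butyldimethylsilyl)oxy]-4-methylpent-3-en-1-yl}-1,2-dimethylcyclopentyl]methanol
Conditions: HF·pyridine, pyridine, THF, 0 °C → rt
Reagents that add atoms: none
Why: Selective desilylation: pyridine-buffered fluoride cleaves the primary silyl ether much faster than the secondary one, which sits next to a quaternary carbon.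

Step 13
Reactants: 15 primary alcohol
Product: 16 (1S,2R)-2-{1-[(tert-butyldimethylsilyl)oxy]-4-methylpent-3-en-1-yl}-1,2-dimethylcyclopentane-1-carbaldehyde
Conditions: Dess–Martin periodinane, CH2Cl2, rt
Reagents that add atoms: none
Why: Dess–Martin oxidation of the neopentyl primary alcohol gives the non-enolisable aldehyde under neutral conditions.

Step 14
Reactants: 16 arm aldehyde
Product: 18 2-[(1R,2R)-2-{1-[(tert-butyldimethylsilyl)oxy]-4-methylpent-3-en-1-yl}-1,2-dimethylcyclopentyl]acetaldehyde, via enol ether 17 (not isolated)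
Conditions: Ph3P(CH2OMe)Cl, t-BuOK, THF, 0 °C → rt; then 1 M aq. HCl, THF, 0 °C → rt
Reagents that add atoms: (methoxymethyl)triphenylphosphonium chloride COC[P+](c1ccccc1)(c1ccccc1)c1ccccc1.[Cl-]; water O
Why: Wittig methoxymethylenation followed by acid hydrolysis of the enol ether in the same flask is the standard one-carbon homologation of an aldehyde, the small ylide still reaches an aldehyde on a quaternary carbon, and the hindered secondary silyl ether tolerates brief dilute acid.

Step 15
Reactants: 18 homologated aldehyde
Product: 19 1-[(1R,2R)-2-{1-[(tert-butyldimethylsilyl)oxy]-4-methylpent-3-en-1-yl}-1,2-dimethylcyclopentyl]pent-4-yn-2-ol (carbinol epimers)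
Conditions: propargyl bromide, Zn dust, THF, 0 °C → rt; aq. NH4Cl
Reagents that add atoms: propargyl bromide C#CCBr
Why: Barbier-type propargylation: the allenylzinc species formed in situ adds through an SE2′ transition state to give the homopropargylic alcohol, whose carbinol centre is oxidised later.

Step 16
Reactants: 20 2-hydroxy-3-methylbenzaldehyde
Product: 21 2-[(tert-butyldimethylsilyl)oxy]-3-methylbenzaldehyde
Conditions: TBSCl, imidazole, DMF, rt
Reagents that add atoms: tert-butyldimethylsilyl chloride CC(C)(C)[Si](C)(C)Cl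
Why: Standard silylation of the phenol gives an aryl silyl ether that survives hydride, organoaluminium and palladium steps and is later removed by fluoride without acid.

Step 17
Reactants: 21 silylated aldehyde
Product: 22 {2-[(tert-butyldimethylsilyl)oxy]-3-methylphenyl}methanol
Conditions: NaBH4, MeOH, 0 °C
Reagents that add atoms: none
Why: Borohydride reduction of the aryl aldehyde to the benzylic alcohol, kept short at 0 °C to avoid O-to-O silyl migration.

Step 18
Reactants: 22 benzylic alcohol
Product: 23 tert-butyl[2-(chloromethyl)-6-methylphenoxy]dimethylsilane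
Conditions: NCS, PPh3, CH2Cl2, 0 °C → rt
Reagents that add atoms: N-chlorosuccinimide O=C1CCC(=O)N1Cl
Why: Appel-type chlorination through the alkoxyphosphonium salt converts the benzylic alcohol into the chloride under neutral conditions that keep the aryl silyl ether.

Step 19
Reactants: 19 homopropargylic alcohol; 23 benzylic chloride
Product: 25 (4E)-1-[(1R,2R)-2-{1-[(tert-butyldimethylsilyl)oxy]-4-methylpent-3-en-1-yl}-1,2-dimethylcyclopentyl]-6-{2-[(tert-butyldimethylsilyl)oxy]-3-methylphenyl}-4-methylhex-4-en-2-ol, via alkenylalane 24 (not isolated)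
Conditions: Me3Al (4 equiv), Cp2ZrCl2 (0.5 equiv), CH2Cl2, 0 °C → rt; volatiles removed; then 23, Pd(PPh3)4 (5 mol %), THF, rt
Reagents that add atoms: trimethylaluminium C[Al](C)C
Why: Zirconium-catalysed syn-methylalumination of the terminal alkyne (Negishi carboalumination, the hydroxyl carried as its aluminium alkoxide) puts methyl on the internal and aluminium on the terminal carbon, and palladium-catalysed coupling of the alkenylalane with the benzylic chloride proceeds with retention, so the trisubstituted alkene is formed as the E isomer.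

Step 20
Reactants: 25 coupled bis-silyl ether
Product: 26 (4E)-1-[(1R,2R)-2-(1-hydroxy-4-methylpent-3-en-1-yl)-1,2-dimethylcyclopentyl]-6-(2-hydroxy-3-methylphenyl)-4-methylhex-4-en-2-ol
Conditions: TBAF (3 equiv), THF, rt → 50 °C
Reagents that add atoms: none
Why: Fluoride-mediated desilylation removes the aryl and the hindered secondary silyl ethers in one operation under non-acidic conditions, which avoids chroman formation from the ortho-allylic phenol.

Step 21
Reactants: 26 phenol diol
Product: 27 2-{(2E)-5-hydroxy-6-[(1R,2R)-2-(1-hydroxy-4-methylpent-3-en-1-yl)-1,2-dimethylcyclopentyl]-3-methylhex-2-en-1-yl}-6-methylcyclohexa-2,5-diene-1,4-dione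
Conditions: Co(salen) (salcomine, 15 mol %), O2 (1 atm), MeCN, rt
Reagents that add atoms: dioxygen O=O
Why: Cobalt–salen-catalysed aerobic oxidation of a 2,6-dialkylphenol with a free para position gives the 1,4-benzoquinone and leaves secondary alcohols and trisubstituted alkenes untouched.

Step 22
Reactants: 27 quinone diol
Product: 28 2-{(2E)-6-[(1R,2R)-1,2-dimethyl-2-(4-methylpent-3-enoyl)cyclopentyl]-3-methyl-5-oxohex-2-en-1-yl}-6-methylcyclohexa-2,5-diene-1,4-dione (target)
Conditions: Dess–Martin periodinane (3 equiv), pyridine, CH2Cl2, 0 °C → rt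
Reagents that add atoms: none
Why: Dess–Martin oxidation of both homoallylic carbinols under buffered, neutral conditions gives the two β,γ-unsaturated ketones without moving the double bonds into conjugation, and the quinone is inert to the oxidant.

**Compound list**
1 | ethyl 2-oxocyclohexane-1-carboxylate | CCOC(=O)C1CCCCC1=O | starting material
2 | D-valine tert-butyl ester | CC(C)[C@@H](N)C(=O)OC(C)(C)C | starting material
3 | ethyl 2-{[(2R)-1-tert-butoxy-3-methyl-1-oxobutan-2-yl]amino}cyclohex-1-ene-1-carboxylate | CCOC(=O)C1=C(N[C@H](C(C)C)C(=O)OC(C)(C)C)CCCC1 | intermediate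
4 | ethyl (1S)-2-{[(2R)-1-tert-butoxy-3-methyl-1-oxobutan-2-yl]imino}-1-methylcyclohexane-1-carboxylate | CCOC(=O)[C@@]1(C)CCCCC1=N[C@H](C(C)C)C(=O)OC(C)(C)C | intermediate (not isolated)
5 | ethyl (1S)-1-methyl-2-oxocyclohexane-1-carboxylate | CCOC(=O)[C@@]1(C)CCCCC1=O | intermediate
6 | ethyl (1S)-1-methyl-2-{[(trifluoromethyl)sulfonyl]oxy}cyclohex-2-ene-1-carboxylate | CCOC(=O)[C@@]1(C)CCCC=C1OS(=O)(=O)C(F)(F)F | intermediate
7 | ethyl (1S)-1,2-dimethylcyclohex-2-ene-1-carboxylate | CCOC(=O)[C@@]1(C)CCCC=C1C | intermediate
8 | [(1S)-1,2-dimethylcyclohex-2-en-1-yl]methanol | OC[C@@]1(C)CCCC=C1C | intermediate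
9 | [(1S,2R,6R)-1,2-dimethyl-7-oxabicyclo[4.1.0]heptan-2-yl]methanol (oxygen cis to CH2OH) | OC[C@@]1(C)CCC[C@H]2O[C@@]12C | intermediate
10 | tert-butyl{[(1S,2R,6R)-1,2-dimethyl-7-oxabicyclo[4.1.0]heptan-2-yl]methoxy}dimethylsilane | CC(C)(C)[Si](C)(C)OC[C@@]1(C)CCC[C@H]2O[C@@]12C | intermediate (key-step precursor)
11 | (1R,2S)-2-{[(tert-butyldimethylsilyl)oxy]methyl}-1,2-dimethylcyclopentane-1-carbaldehyde (formyl cis to the arm) | O=C[C@]1(C)CCC[C@]1(C)CO[Si](C)(C)C(C)(C)C | intermediate (key-step product)
12 | 1-[(1R,2S)-2-{[(tert-butyldimethylsilyl)oxy]methyl}-1,2-dimethylcyclopentyl]but-3-en-1-ol (carbinol epimers) | C=CCC(O)[C@]1(C)CCC[C@]1(C)CO[Si](C)(C)C(C)(C)C | intermediate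
13 | 1-[(1R,2S)-2-{[(tert-butyldimethylsilyl)oxy]methyl}-1,2-dimethylcyclopentyl]-4-methylpent-3-en-1-ol | CC(C)=CCC(O)[C@]1(C)CCC[C@]1(C)CO[Si](C)(C)C(C)(C)C | intermediate
14 | tert-butyl({1-[(1R,2S)-2-{[(tert-butyldimethylsilyl)oxy]methyl}-1,2-dimethylcyclopentyl]-4-methylpent-3-en-1-yl}oxy)dimethylsilane | CC(C)=CCC(O[Si](C)(C)C(C)(C)C)[C@]1(C)CCC[C@]1(C)CO[Si](C)(C)C(C)(C)C | intermediate
15 | [(1S,2R)-2-{1-[(tert-butyldimethylsilyl)oxy]-4-methylpent-3-en-1-yl}-1,2-dimethylcyclopentyl]methanol | CC(C)=CCC(O[Si](C)(C)C(C)(C)C)[C@]1(C)CCC[C@]1(C)CO | intermediate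
16 | (1S,2R)-2-{1-[(tert-butyldimethylsilyl)oxy]-4-methylpent-3-en-1-yl}-1,2-dimethylcyclopentane-1-carbaldehyde | CC(C)=CCC(O[Si](C)(C)C(C)(C)C)[C@]1(C)CCC[C@]1(C)C=O | intermediate
17 | tert-butyl({1-[(1R,2R)-2-(2-methoxyethenyl)-1,2-dimethylcyclopentyl]-4-methylpent-3-en-1-yl}oxy)dimethylsilane (E/Z) | CC(C)=CCC(O[Si](C)(C)C(C)(C)C)[C@]1(C)CCC[C@]1(C)C=COC | intermediate (not isolated)
18 | 2-[(1R,2R)-2-{1-[(tert-butyldimethylsilyl)oxy]-4-methylpent-3-en-1-yl}-1,2-dimethylcyclopentyl]acetaldehyde | CC(C)=CCC(O[Si](C)(C)C(C)(C)C)[C@]1(C)CCC[C@]1(C)CC=O | intermediate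
19 | 1-[(1R,2R)-2-{1-[(tert-butyldimethylsilyl)oxy]-4-methylpent-3-en-1-yl}-1,2-dimethylcyclopentyl]pent-4-yn-2-ol (carbinol epimers) | CC(C)=CCC(O[Si](C)(C)C(C)(C)C)[C@]1(C)CCC[C@]1(C)CC(O)CC#C | intermediate
20 | 2-hydroxy-3-methylbenzaldehyde | Cc1cccc(C=O)c1O | starting material
21 | 2-[(tert-butyldimethylsilyl)oxy]-3-methylbenzaldehyde | Cc1cccc(C=O)c1O[Si](C)(C)C(C)(C)C | intermediate
22 | {2-[(tert-butyldimethylsilyl)oxy]-3-methylphenyl}methanol | Cc1cccc(CO)c1O[Si](C)(C)C(C)(C)C | intermediate
23 | tert-butyl[2-(chloromethyl)-6-methylphenoxy]dimethylsilane | Cc1cccc(CCl)c1O[Si](C)(C)C(C)(C)C | intermediate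
24 | (E)-alkenyldimethylalane from 19, as its dimethylaluminium alkoxide | CC(C)=CCC(O[Si](C)(C)C(C)(C)C)[C@]1(C)CCC[C@]1(C)CC(O[Al](C)C)C/C(C)=C/[Al](C)C | intermediate (not isolated)
25 | (4E)-1-[(1R,2R)-2-{1-[(tert-butyldimethylsilyl)oxy]-4-methylpent-3-en-1-yl}-1,2-dimethylcyclopentyl]-6-{2-[(tert-butyldimethylsilyl)oxy]-3-methylphenyl}-4-methylhex-4-en-2-ol | CC(C)=CCC(O[Si](C)(C)C(C)(C)C)[C@]1(C)CCC[C@]1(C)CC(O)C/C(C)=C/Cc1cccc(C)c1O[Si](C)(C)C(C)(C)C | intermediate
26 | (4E)-1-[(1R,2R)-2-(1-hydroxy-4-methylpent-3-en-1-yl)-1,2-dimethylcyclopentyl]-6-(2-hydroxy-3-methylphenyl)-4-methylhex-4-en-2-ol | CC(C)=CCC(O)[C@]1(C)CCC[C@]1(C)CC(O)C/C(C)=C/Cc1cccc(C)c1O | intermediate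
27 | 2-{(2E)-5-hydroxy-6-[(1R,2R)-2-(1-hydroxy-4-methylpent-3-en-1-yl)-1,2-dimethylcyclopentyl]-3-methylhex-2-en-1-yl}-6-methylcyclohexa-2,5-diene-1,4-dione | CC(C)=CCC(O)[C@]1(C)CCC[C@]1(C)CC(O)C/C(C)=C/CC1=CC(=O)C=C(C)C1=O | intermediate
28 | 2-{(2E)-6-[(1R,2R)-1,2-dimethyl-2-(4-methylpent-3-enoyl)cyclopentyl]-3-methyl-5-oxohex-2-en-1-yl}-6-methylcyclohexa-2,5-diene-1,4-dione | CC(C)=CCC(=O)[C@]1(C)CCC[C@]1(C)CC(=O)C/C(C)=C/CC1=CC(=O)C=C(C)C1=O | target

**Step count**
Total: 22 steps. Longest linear sequence: 19 steps (steps 1–15 and 19–22); the aryl branch is steps 16–18.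

**The three steps most likely to fail**

1. Step 8 (ring contraction). What may go wrong: the hydride on the secondary epoxide carbon migrates instead of the ring methylene, because the conformer that aligns C–H behind the breaking C–O bond also keeps the bulky aluminium-bound oxygen away from the cis arm; the outcome would be a cyclohexanone and no ring contraction. Fallback, from 10 back to 11: the hydride shift is used instead of fought. Epoxide 10 is isomerised deliberately with a small cationic Lewis acid (catalytic SbF5, toluene, −78 °C) to (3S)-3-{[(tert-butyldimethylsilyl)oxy]methyl}-2,3-dimethylcyclohexan-1-one F1. This is chlorinated at the more substituted α-carbon (SO2Cl2, CH2Cl2, 0 °C) to (3R)-2-chloro-3-{[(tert-butyldimethylsilyl)oxy]methyl}-2,3-dimethylcyclohexan-1-one F2. Favorskii rearrangement (NaOMe, MeOH, 0 °C → rt) contracts the ring to methyl (1R,2S)-2-{[(tert-butyldimethylsilyl)oxy]methyl}-1,2-dimethylcyclopentane-1-carboxylate F3: the cyclopropanone opens toward the less substituted carbanion, so the ester stays on the methyl-bearing carbon, and closure with that methyl turned away from the CH2OTBS group should give the same cis arrangement (to be checked by NOE before merging). LiAlH4 reduction to [(1R,2S)-2-{[(tert-butyldimethylsilyl)oxy]methyl}-1,2-dimethylcyclopentyl]methanol F4 and Dess–Martin oxidation return 11. The same C1–C5 bond is formed, by a different mechanism that has no hydride-shift channel.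

2. Step 19 (carboalumination and coupling in one flask). What may go wrong: slow carbometalation of the alkoxide-bearing alkyne, protodealumination before coupling, or transfer of methyl instead of the alkenyl group to the benzylic palladium species. Fallback, from 19 and 23 back to 25: the two events are separated and the polarity of the coupling is inverted. The carboalumination of 19 is quenched with iodine (THF, −30 °C) to (4E)-1-[(1R,2R)-2-{1-[(tert-butyldimethylsilyl)oxy]-4-methylpent-3-en-1-yl}-1,2-dimethylcyclopentyl]-5-iodo-4-methylpent-4-en-2-ol F5, which can be purified. Chloride 23 is converted with zinc dust and LiCl (THF, rt) into {2-[(tert-butyldimethylsilyl)oxy]-3-methylbenzyl}zinc chloride F6. Negishi coupling of F5 with excess F6 (Pd(PPh3)4, THF, rt → 50 °C) gives 25 with retention of the alkene geometry.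

3. Step 14 (one-carbon homologation). What may go wrong: the ylide fails to reach a formyl group flanked by two quaternary carbons, or the acid needed for enol-ether hydrolysis removes the secondary silyl ether or hydrates the prenyl alkene. Fallback, from 16 back to 18: Seyferth–Gilbert homologation with the Ohira–Bestmann reagent (K2CO3, MeOH, rt), which works well on non-enolisable aldehydes, gives tert-butyl({1-[(1R,2R)-2-ethynyl-1,2-dimethylcyclopentyl]-4-methylpent-3-en-1-yl}oxy)dimethylsilane F7. Anti-Markovnikov hydroboration of the terminal alkyne with dicyclohexylborane (THF, 0 °C), which leaves the trisubstituted alkene alone, then buffered oxidation (NaBO3·4H2O, THF/H2O) delivers aldehyde 18 without any acid.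

**Further compounds**
F1 | step 8 | (3S)-3-{[(tert-butyldimethylsilyl)oxy]methyl}-2,3-dimethylcyclohexan-1-one (C2 epimers) | CC(C)(C)[Si](C)(C)OC[C@@]1(C)CCCC(=O)C1C
F2 | step 8 | (3R)-2-chloro-3-{[(tert-butyldimethylsilyl)oxy]methyl}-2,3-dimethylcyclohexan-1-one (C2 epimers) | CC(C)(C)[Si](C)(C)OC[C@@]1(C)CCCC(=O)C1(C)Cl
F3 | step 8 | methyl (1R,2S)-2-{[(tert-butyldimethylsilyl)oxy]methyl}-1,2-dimethylcyclopentane-1-carboxylate | COC(=O)[C@]1(C)CCC[C@]1(C)CO[Si](C)(C)C(C)(C)C
F4 | step 8 | [(1R,2S)-2-{[(tert-butyldimethylsilyl)oxy]methyl}-1,2-dimethylcyclopentyl]methanol | OC[C@]1(C)CCC[C@]1(C)CO[Si](C)(C)C(C)(C)C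
F5 | step 19 | (4E)-1-[(1R,2R)-2-{1-[(tert-butyldimethylsilyl)oxy]-4-methylpent-3-en-1-yl}-1,2-dimethylcyclopentyl]-5-iodo-4-methylpent-4-en-2-ol | CC(C)=CCC(O[Si](C)(C)C(C)(C)C)[C@]1(C)CCC[C@]1(C)CC(O)C/C(C)=C/I
F6 | step 19 | {2-[(tert-butyldimethylsilyl)oxy]-3-methylbenzyl}zinc chloride | Cc1cccc(C[Zn]Cl)c1O[Si](C)(C)C(C)(C)C
F7 | step 14 | tert-butyl({1-[(1R,2R)-2-ethynyl-1,2-dimethylcyclopentyl]-4-methylpent-3-en-1-yl}oxy)dimethylsilane | CC(C)=CCC(O[Si](C)(C)C(C)(C)C)[C@]1(C)CCC[C@]1(C)C#C
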